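I began with the easy step of counting turnovers per enzyme, N = c(Rx)/c(Vy charged), the turnover number, since that count turns any Rx percentage into something comparable across charges.

| flask | Uv | Vy | temperature | remark | time |
|---|---|---|---|---|---|
| midnight | 0.10 M | 14 µM | 35 °C | run made earlier |  |
| noon | 0.10 M | 56 µM | 48 °C | run made earlier |  |
| spring | 0.20 M | 28 µM | 35 °C | run made earlier |  |
| grey | 0.10 M | 28 µM | 40 °C |  | 15 min |
| violet | 0.10 M | 28 µM | 55 °C |  | 15 min |
| blue | 0.10 M | 28 µM |  | at 55 °C until 8.0 min, from then on at 40 °C | 15 min |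

| run | time / min | Rx / % | Uv / % |
|---|---|---|---|
| midnight | 1.00 | 2.4 | 83.9 |
| midnight | 3.00 | 5.6 | 61.5 |
| midnight | 6.00 | 12.2 | 38.4 |
| midnight | 10.0 | 18.1 | 25.3 |
| noon | 0.667 | 8.9 | 64.6 |
| noon | 1.50 | 17.9 | 41.8 |
| noon | 4.00 | 24.1 | 26.0 |
| noon | 10.0 | 24.7 | 26.3 |
| spring | 2.50 | 7.0 | 66.0 |
| spring | 5.00 | 14.8 | 44.1 |
| spring | 6.00 | 16.0 | 37.9 |
| spring | 10.0 | 23.7 | 23.2 |

(scatter of a reading: 1 percentage point)

* the flask that comes out highest in amount of Rx, in percent of the Uv charged, or "all alike" when all lie within 1.5 percentage points (grey / violet / blue / all alike)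
* Rx at the end, in percent of the Uv charged, grey
* Rx at the end, in percent of the Uv charged, violet
* Rx at the end, in percent of the Uv charged, blue

- the analysis behind the earlier runs scatters by 1 percentage point, standard deviation

The bench rule says that at fixed Uv and temperature Rx grows with Vy and with time, so I took the pace from the midnight run at its last reading:

pace = 129 min⁻¹

Over the flask's time this gives what I called the clock count, the turnovers a Vy can make at that pace:

clock count = 1940

For grey this means 54.3% Rx, but midnight's Uv had already fallen to 25.3% with Rx at 18.1%, so I held that figure to be generous.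

The rule's border showed in the noon run, where Rx stood at 24.1% and then 24.7%, flat within the scatter. The count there stopped at a reading of

N = 441

so the clock count exceeds noon's stopping count by a factor of 4.40. Noon's early slope, carried straight up to that last reading, meets it after about 2.07 min, which I took as a working life; this is a crossing of two lines and not the end of Rx, for the noon readings still climb from 17.9% at 1.50 min to 24.1% at 4.00 min.

Violet is hotter than noon, so I reckoned its Rx below 12.3%. Blue's change at 8.0 min comes after 3.86 such lives, so I expected blue to match violet and grey to come out highest.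

The forecast said grey, with 33%, 4.5% and 4.5% for grey, violet and blue, holding that “the flat noon plateau implies irreversible loss”.

The flasks gave grey as highest, with 33.7% in grey, 4.74% in violet and 4.74% in blue.

    Dx ⇌ Vy + Rx (K = 0.270 M, k = 7.32 s⁻¹, Ea = 73.0 kJ mol⁻¹, ΔH = −38.0 kJ mol⁻¹)
    Uv + Vy ⇌ Dx (K = 15.1 M⁻¹, k = 1.15 × 10⁵ M⁻¹ s⁻¹, Ea = 14.0 kJ mol⁻¹, ΔH = −79.0 kJ mol⁻¹)
    Vy → Ry (k = 9.68 × 10⁻⁴ s⁻¹, Ea = 103 kJ mol⁻¹)
    Uv ⇌ Ze (K = 2.60, k = 0.00391 s⁻¹, Ea = 80.0 kJ mol⁻¹, ΔH = −32.0 kJ mol⁻¹)
    Vy → Ym (k = 4.00 × 10⁻⁴ s⁻¹, Ea = 249 kJ mol⁻¹)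
    (constants at 40 °C)

Grey made 1200 turnovers of its clock count of 1940, while violet stopped at 169. The main reason for violet's small count is the falling back of Dx to Uv + Vy: with that step struck out, violet's Rx rises from 4.74% to 99.2%.

For a neighbour of grey, the same flask with 7.0 × 10⁻⁶ M of Vy, the clock count gives 13.6% Rx, and the flask gives 11.7%.

All runs come from a simulation on assumed constants; scatter was added.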